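**Strategy**

The synthesis rests on building ring C of the lower (epicatechin) unit with ring A in reversed polarity: its benzylic carbon C4 acts as a nucleophile and its ring carbon C8a as an electrophile, while O1 arrives on C2 of a mandelate-derived aldehyde whose carbonyl carbon is C3. In one flask a 2,4,6-trifluorobenzyl Grignard reagent adds to this aldehyde under chelation control (C3–C4, new C3 stereocentre), fluoride unmasks the C2 oxygen, and the alkoxide displaces the ortho fluorine (O1–C8a). The step exploits the ortho relationship of C4a and C8a on ring A and the syn C2/C3 diol. Fluorine-to-benzyloxy exchange, 4β→8 coupling with an epiafzelechin C4 electrophile, double galloylation and hydrogenolysis finish the route.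

Key step: step 5

Assumption: the target is read as epiafzelechin 3-O-gallate-(4β→8)-epicatechin 3-O-gallate (both units 2R,3R, interflavan bond trans to the upper C3 oxygen), and (−)-epiafzelechin is taken as a purchasable flavan-3-ol.

**Route**

Step 1
Reactants: 1 4-bromo-1,2-bis(benzyloxy)benzene; 2 dimethyl oxalate
Product: 4 methyl 2-[3,4-bis(benzyloxy)phenyl]-2-oxoacetate, via aryl Grignard reagent 3 (not isolated)
Conditions: Mg, THF, 40 °C; then added to 2 (3 equiv), THF, −78 °C; aq. NH4Cl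
Reagents that add atoms: none
Why: Grignard acylation of one ester group of excess dimethyl oxalate at low temperature, where the tetrahedral adduct resists a second addition, should give the aryl glyoxylate.

Step 2
Reactants: 4 methyl 2-[3,4-bis(benzyloxy)phenyl]-2-oxoacetate
Product: 5 methyl (2R)-2-[3,4-bis(benzyloxy)phenyl]-2-hydroxyacetate
Conditions: RuCl[(S,S)-TsDPEN](p-cymene) (1 mol %), HCO2H/Et3N (5:2), EtOAc, 25 °C
Reagents that add atoms: none
Why: Noyori–Ikariya asymmetric transfer hydrogenation of the aryl α-keto ester, in which the (S,S)-catalyst should deliver hydride in the same spatial sense as for aryl ketones and so give the (R)-mandelate, sets the future C2 stereocentre.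

Step 3
Reactants: 5 methyl (2R)-2-[3,4-bis(benzyloxy)phenyl]-2-hydroxyacetate
Product: 6 methyl (2R)-2-[3,4-bis(benzyloxy)phenyl]-2-({[tri(propan-2-yl)silyl]oxy}methoxy)acetate
Conditions: i-Pr3SiOCH2Cl, i-Pr2NEt, Bu4NI (cat.), CH2Cl2, 0 to 25 °C
Reagents that add atoms: (chloromethoxy)tri(propan-2-yl)silane, ClCO[Si](C(C)C)(C(C)C)C(C)C
Why: Base-mediated O-alkylation gives a silyloxymethyl acetal that survives hydride and Grignard reagents, can chelate magnesium through its inner oxygen and is cleaved by fluoride, without touching the stereocentre.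

Step 4
Reactants: 6 methyl (2R)-2-[3,4-bis(benzyloxy)phenyl]-2-({[tri(propan-2-yl)silyl]oxy}methoxy)acetate
Product: 7 (2R)-2-[3,4-bis(benzyloxy)phenyl]-2-({[tri(propan-2-yl)silyl]oxy}methoxy)acetaldehyde
Conditions: i-Bu2AlH (1.1 equiv), toluene, −78 °C; aq. KNaC4H4O6; used at once
Reagents that add atoms: none
Why: Partial reduction of an α-alkoxy ester with i-Bu2AlH at −78 °C should stop at the aldehyde, which is used immediately to avoid enolisation at C2.

Step 5
Reactants: 7 (2R)-2-[3,4-bis(benzyloxy)phenyl]-2-({[tri(propan-2-yl)silyl]oxy}methoxy)acetaldehyde; 8 2-(bromomethyl)-1,3,5-trifluorobenzene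
Product: 12 (2R,3R)-2-[3,4-bis(benzyloxy)phenyl]-5,7-difluoro-3,4-dihydro-2H-chromen-3-ol, via benzylic Grignard reagent 9 (not isolated), via magnesium alkoxide adduct 10 (not isolated), via free benzylic alkoxide 11 (not isolated)
Conditions: 8, Mg, Et2O, 0 °C; added to 7 in toluene/Et2O, −78 °C; then Bu4NF (THF, dried over 4 Å molecular sieves), DMPU, −78 to 40 °C; H2O
Reagents that add atoms: none
Why: The benzylic Grignard reagent 9 adds to the aldehyde carbon C3 of 7 held in a five-membered magnesium chelate between the carbonyl oxygen and the inner acetal oxygen O1 (C3–C4 bond), fluoride then cleaves the silyl acetal, the hemiformal loses formaldehyde, and the liberated C2 alkoxide attacks ring A carbon C8a by addition–elimination (O1–C8a bond), the expelled fluoride sustaining the desilylation. The closest known reaction types are the Cram-chelate Grignard addition to α-(alkoxymethoxy) aldehydes, fluoride cleavage of silyloxymethyl ethers and intramolecular SNAr chroman closure on polyfluoroarenes, here run as one telescoped sequence. Ring C closes in the 6-exo-trig mode onto the arene π system, activated by the two fluorines meta to C8a. The C3 stereocentre is set by the chelate, the nucleophile entering past the C2 hydrogen and away from the aryl group to give the syn (2R,3R) relationship, while C2 is carried over from 7 with retention because its C–O bond is never broken. The step needs O1 and not the C3 oxygen to close on ring A: the C3 alkoxide could only form a five-membered ring, for which its two-atom tether cannot bring oxygen over the π face of C8a or C5, whereas O1 reaches either of the two equivalent ortho fluorines in a strain-free six-membered transition state and the para fluorine is out of reach. Attack of the Grignard reagent through its own ortho position is excluded because both ortho carbons carry fluorine.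

Step 6
Reactants: 12 (2R,3R)-2-[3,4-bis(benzyloxy)phenyl]-5,7-difluoro-3,4-dihydro-2H-chromen-3-ol
Product: 13 5,7,3',4'-tetra-O-benzyl-(−)-epicatechin
Conditions: BnOH, NaH (excess), DMPU, 110 °C
Reagents that add atoms: benzyl alcohol, OCc1ccccc1
Why: Twofold intermolecular SNAr of the remaining ring A fluorines by sodium benzyl oxide in a dipolar aprotic solvent should install the 5- and 7-oxygens, C2 and C3 being inert because neither bears an acidic hydrogen or a leaving group.

Step 7
Reactants: 14 (−)-epiafzelechin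
Product: 15 5,7,4'-tri-O-benzyl-(−)-epiafzelechin
Conditions: BnBr, K2CO3, DMF, 0 to 25 °C
Reagents that add atoms: benzyl bromide, BrCc1ccccc1
Why: Williamson etherification of the three phenols, which are far more acidic than the secondary C3 hydroxyl, should leave that hydroxyl free.

Step 8
Reactants: 15 5,7,4'-tri-O-benzyl-(−)-epiafzelechin
Product: 16 4β-(2-ethoxyethoxy)-5,7,4'-tri-O-benzyl-(−)-epiafzelechin
Conditions: DDQ (2 equiv), 2-ethoxyethanol, CH2Cl2, 25 °C
Reagents that add atoms: 2-ethoxyethanol, CCOCCO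
Why: DDQ benzylic oxidation removes hydride from C4, the position activated by ring A and its oxygens, and the alcohol should add at C4 trans to the C3 hydroxyl to give an ionisable C4 ether.

Step 9
Reactants: 16 4β-(2-ethoxyethoxy)-5,7,4'-tri-O-benzyl-(−)-epiafzelechin; 13 5,7,3',4'-tetra-O-benzyl-(−)-epicatechin
Product: 17 hepta-O-benzyl epiafzelechin-(4β→8)-epicatechin
Conditions: 13 (3 equiv), Me3SiOTf (cat.), CH2Cl2, −78 °C; Et3N
Reagents that add atoms: none
Why: Lewis-acid ionisation at C4 and Friedel–Crafts alkylation at C8 of ring A of 13, its most nucleophilic position, with attack anti to the upper C3 oxygen, should set the new C4 stereocentre 3,4-trans (4β), excess 13 holding back oligomerisation.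

Step 10
Reactants: 17 hepta-O-benzyl epiafzelechin-(4β→8)-epicatechin; 18 3,4,5-tris(benzyloxy)benzoic acid
Product: 19 hepta-O-benzyl epiafzelechin-(4β→8)-epicatechin 3,3'-bis[3,4,5-tris(benzyloxy)benzoate]
Conditions: 18 (4 equiv), DCC, DMAP, CH2Cl2, 25 °C
Reagents that add atoms: none
Why: Steglich esterification acylates both secondary C3 hydroxyls with retention, since no C–O bond at a stereocentre is broken.

Step 11
Reactants: 19 hepta-O-benzyl epiafzelechin-(4β→8)-epicatechin 3,3'-bis[3,4,5-tris(benzyloxy)benzoate]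
Product: 20 epiafzelechin 3-O-gallate-(4β→8)-epicatechin 3-O-gallate
Conditions: H2 (1 atm), Pd(OH)2 on carbon, THF/MeOH/H2O, 25 °C
Reagents that add atoms: none
Why: Hydrogenolysis of all thirteen benzyl ethers under neutral conditions should leave the two esters, the interflavan bond and every stereocentre intact.

**Compound list**

1 | 4-bromo-1,2-bis(benzyloxy)benzene | Brc1ccc(OCc2ccccc2)c(OCc2ccccc2)c1 | starting material
2 | dimethyl oxalate | COC(=O)C(=O)OC | starting material
3 | [3,4-bis(benzyloxy)phenyl]magnesium bromide (not isolated) | Br[Mg]c1ccc(OCc2ccccc2)c(OCc2ccccc2)c1 | intermediate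
4 | methyl 2-[3,4-bis(benzyloxy)phenyl]-2-oxoacetate | COC(=O)C(=O)c1ccc(OCc2ccccc2)c(OCc2ccccc2)c1 | intermediate
5 | methyl (2R)-2-[3,4-bis(benzyloxy)phenyl]-2-hydroxyacetate | COC(=O)[C@H](O)c1ccc(OCc2ccccc2)c(OCc2ccccc2)c1 | intermediate
6 | methyl (2R)-2-[3,4-bis(benzyloxy)phenyl]-2-({[tri(propan-2-yl)silyl]oxy}methoxy)acetate | COC(=O)[C@H](OCO[Si](C(C)C)(C(C)C)C(C)C)c1ccc(OCc2ccccc2)c(OCc2ccccc2)c1 | intermediate
7 | (2R)-2-[3,4-bis(benzyloxy)phenyl]-2-({[tri(propan-2-yl)silyl]oxy}methoxy)acetaldehyde | O=C[C@H](OCO[Si](C(C)C)(C(C)C)C(C)C)c1ccc(OCc2ccccc2)c(OCc2ccccc2)c1 | intermediate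
8 | 2-(bromomethyl)-1,3,5-trifluorobenzene (2,4,6-trifluorobenzyl bromide) | BrCc1c(F)cc(F)cc1F | starting material
9 | (2,4,6-trifluorobenzyl)magnesium bromide (not isolated) | Br[Mg]Cc1c(F)cc(F)cc1F | intermediate
10 | bromomagnesium (1R,2R)-1-[3,4-bis(benzyloxy)phenyl]-1-({[tri(propan-2-yl)silyl]oxy}methoxy)-3-(2,4,6-trifluorophenyl)propan-2-olate (not isolated) | Br[Mg]O[C@H](Cc1c(F)cc(F)cc1F)[C@H](OCO[Si](C(C)C)(C(C)C)C(C)C)c1ccc(OCc2ccccc2)c(OCc2ccccc2)c1 | intermediate
11 | (1R,2R)-1-[3,4-bis(benzyloxy)phenyl]-3-(2,4,6-trifluorophenyl)propane-1,2-diol, present as its alkoxide (not isolated) | O[C@H](Cc1c(F)cc(F)cc1F)[C@H](O)c1ccc(OCc2ccccc2)c(OCc2ccccc2)c1 | intermediate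
12 | (2R,3R)-2-[3,4-bis(benzyloxy)phenyl]-5,7-difluoro-3,4-dihydro-2H-chromen-3-ol | O[C@@H]1Cc2c(F)cc(F)cc2O[C@@H]1c1ccc(OCc2ccccc2)c(OCc2ccccc2)c1 | intermediate
13 | 5,7,3',4'-tetra-O-benzyl-(−)-epicatechin, (2R,3R)-5,7-bis(benzyloxy)-2-[3,4-bis(benzyloxy)phenyl]-3,4-dihydro-2H-chromen-3-ol | O[C@@H]1Cc2c(OCc3ccccc3)cc(OCc3ccccc3)cc2O[C@@H]1c1ccc(OCc2ccccc2)c(OCc2ccccc2)c1 | intermediate
14 | (−)-epiafzelechin, (2R,3R)-2-(4-hydroxyphenyl)-3,4-dihydro-2H-chromene-3,5,7-triol | O[C@@H]1Cc2c(O)cc(O)cc2O[C@@H]1c1ccc(O)cc1 | starting material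
15 | 5,7,4'-tri-O-benzyl-(−)-epiafzelechin | O[C@@H]1Cc2c(OCc3ccccc3)cc(OCc3ccccc3)cc2O[C@@H]1c1ccc(OCc2ccccc2)cc1 | intermediate
16 | 4β-(2-ethoxyethoxy)-5,7,4'-tri-O-benzyl-(−)-epiafzelechin (C4 alkoxy group trans to the C3 hydroxyl) | O[C@@H]1[C@@H](OCCOCC)c2c(OCc3ccccc3)cc(OCc3ccccc3)cc2O[C@@H]1c1ccc(OCc2ccccc2)cc1 | intermediate
17 | hepta-O-benzyl epiafzelechin-(4β→8)-epicatechin (both C3 hydroxyls free, upper unit 2,3-cis-3,4-trans, lower unit 2R,3R) | O[C@@H]1[C@@H](c2c(OCc4ccccc4)cc(OCc4ccccc4)c3c2O[C@H](c2ccc(OCc4ccccc4)c(OCc4ccccc4)c2)[C@H](O)C3)c2c(OCc3ccccc3)cc(OCc3ccccc3)cc2O[C@@H]1c1ccc(OCc2ccccc2)cc1 | intermediate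
18 | 3,4,5-tris(benzyloxy)benzoic acid | OC(=O)c1cc(OCc2ccccc2)c(OCc2ccccc2)c(OCc2ccccc2)c1 | starting material
19 | hepta-O-benzyl epiafzelechin-(4β→8)-epicatechin 3,3'-bis[3,4,5-tris(benzyloxy)benzoate] | O=C(O[C@@H]1[C@@H](c2c(OCc4ccccc4)cc(OCc4ccccc4)c3c2O[C@H](c2ccc(OCc4ccccc4)c(OCc4ccccc4)c2)[C@H](OC(=O)c2cc(OCc4ccccc4)c(OCc4ccccc4)c(OCc4ccccc4)c2)C3)c2c(OCc3ccccc3)cc(OCc3ccccc3)cc2O[C@@H]1c1ccc(OCc2ccccc2)cc1)c1cc(OCc2ccccc2)c(OCc2ccccc2)c(OCc2ccccc2)c1 | intermediate
20 | epiafzelechin 3-O-gallate-(4β→8)-epicatechin 3-O-gallate (CNP0291968.1) | O=C(O[C@@H]1[C@@H](c2c(O)cc(O)c3c2O[C@H](c2ccc(O)c(O)c2)[C@H](OC(=O)c2cc(O)c(O)c(O)c2)C3)c2c(O)cc(O)cc2O[C@@H]1c1ccc(O)cc1)c1cc(O)c(O)c(O)c1 | target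

**Step count and risks**

Total step count: 11. Longest linear sequence: 9 steps (steps 1, 2, 3, 4, 5, 6, 9, 10, 11, from compound 1).

The three steps most likely to fail:

Step 5. Chelation control in the Grignard addition may be incomplete, eroding the C3 configuration, and the fluoride-triggered ring closure may stall in the presence of magnesium salts. The fallback separates the two bond formations and sets C3 on the closed ring instead of on the acyclic chelate. It sets out from 7 and 8 and comes back at 12. Grignard reagent 9 is added to 7 as before, but the mixture is worked up to give the carbinol as a mixture of C3 epimers F1. Bu4NF in THF removes the silyloxymethyl group to give the diol mixture F2. NaH in THF/DMF closes ring C by SNAr to the 3-epimeric flavan-3-ols F3. Dess–Martin periodinane oxidises these to the single flavan-3-one F4. LiBH(s-Bu)3 in THF at −78 °C then adds hydride to the face opposite the C2 aryl group and returns the 2,3-cis alcohol 12.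

Step 6. The second fluoride displacement may stall on the ring once it has become electron-rich, or an elimination–addition pathway through an aryne may scramble the substitution pattern. The fallback oxygenates ring A before the annulation. It sets out from 7 and comes back at 13, bypassing 12. 1,3,5-Trifluorobenzene F5 is treated with BnONa (2 equiv, DMF) to give 1,3-bis(benzyloxy)-5-fluorobenzene F6. Vilsmeier–Haack formylation (POCl3, DMF) para to a benzyloxy group gives 2,4-bis(benzyloxy)-6-fluorobenzaldehyde F7. NaBH4 gives [2,4-bis(benzyloxy)-6-fluorophenyl]methanol F8, and PBr3 gives 1,5-bis(benzyloxy)-2-(bromomethyl)-3-fluorobenzene F9. Its benzylic Grignard reagent F10 is added to 7 under the conditions of step 5, forming the magnesium alkoxide adduct F11. Fluoride then releases the alkoxide of the diol F12, which should close on the single ortho fluorine at 80 °C in DMPU to give 13 directly.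

Step 9. Ionisation at C4 may lead to self-condensation of the electrophile into oligomers, and attack may occur at C6 instead of C8 of 13. The fallback changes the C4 leaving group to a thioether that a thiophilic silver salt activates under conditions that do not re-ionise the dimer. It sets out from 16 and comes back at 17. Compound 16 is treated with 1,3-benzothiazole-2-thiol and AlMe3 in CH2Cl2 to give 4β-(1,3-benzothiazol-2-ylsulfanyl)-5,7,4'-tri-O-benzyl-(−)-epiafzelechin F13. AgBF4 in THF at 0 °C then activates F13 in the presence of 13 (3 equiv) to give 17.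

Further compounds
F1 | step 5 | (1R)-1-[3,4-bis(benzyloxy)phenyl]-1-({[tri(propan-2-yl)silyl]oxy}methoxy)-3-(2,4,6-trifluorophenyl)propan-2-ol, mixture of C2 epimers | OC(Cc1c(F)cc(F)cc1F)[C@H](OCO[Si](C(C)C)(C(C)C)C(C)C)c1ccc(OCc2ccccc2)c(OCc2ccccc2)c1
F2 | step 5 | (1R)-1-[3,4-bis(benzyloxy)phenyl]-3-(2,4,6-trifluorophenyl)propane-1,2-diol, mixture of C2 epimers | OC(Cc1c(F)cc(F)cc1F)[C@H](O)c1ccc(OCc2ccccc2)c(OCc2ccccc2)c1
F3 | step 5 | (2R)-2-[3,4-bis(benzyloxy)phenyl]-5,7-difluoro-3,4-dihydro-2H-chromen-3-ol, mixture of C3 epimers | OC1Cc2c(F)cc(F)cc2O[C@@H]1c1ccc(OCc2ccccc2)c(OCc2ccccc2)c1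
F4 | step 5 | (2R)-2-[3,4-bis(benzyloxy)phenyl]-5,7-difluoro-2H-chromen-3(4H)-one | O=C1Cc2c(F)cc(F)cc2O[C@@H]1c1ccc(OCc2ccccc2)c(OCc2ccccc2)c1
F5 | step 6 | 1,3,5-trifluorobenzene | Fc1cc(F)cc(F)c1
F6 | step 6 | 1,3-bis(benzyloxy)-5-fluorobenzene | Fc1cc(OCc2ccccc2)cc(OCc2ccccc2)c1
F7 | step 6 | 2,4-bis(benzyloxy)-6-fluorobenzaldehyde | O=Cc1c(F)cc(OCc2ccccc2)cc1OCc1ccccc1
F8 | step 6 | [2,4-bis(benzyloxy)-6-fluorophenyl]methanol | OCc1c(F)cc(OCc2ccccc2)cc1OCc1ccccc1
F9 | step 6 | 1,5-bis(benzyloxy)-2-(bromomethyl)-3-fluorobenzene | BrCc1c(F)cc(OCc2ccccc2)cc1OCc1ccccc1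
F10 | step 6 | [2,4-bis(benzyloxy)-6-fluorobenzyl]magnesium bromide | Br[Mg]Cc1c(F)cc(OCc2ccccc2)cc1OCc1ccccc1
F11 | step 6 | bromomagnesium (1R,2R)-1-[3,4-bis(benzyloxy)phenyl]-3-[2,4-bis(benzyloxy)-6-fluorophenyl]-1-({[tri(propan-2-yl)silyl]oxy}methoxy)propan-2-olate | Br[Mg]O[C@H](Cc1c(F)cc(OCc2ccccc2)cc1OCc1ccccc1)[C@H](OCO[Si](C(C)C)(C(C)C)C(C)C)c1ccc(OCc2ccccc2)c(OCc2ccccc2)c1
F12 | step 6 | (1R,2R)-1-[3,4-bis(benzyloxy)phenyl]-3-[2,4-bis(benzyloxy)-6-fluorophenyl]propane-1,2-diol, present as its alkoxide | O[C@H](Cc1c(F)cc(OCc2ccccc2)cc1OCc1ccccc1)[C@H](O)c1ccc(OCc2ccccc2)c(OCc2ccccc2)c1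
F13 | step 9 | 4β-(1,3-benzothiazol-2-ylsulfanyl)-5,7,4'-tri-O-benzyl-(−)-epiafzelechin | O[C@@H]1[C@@H](Sc2nc3ccccc3s2)c2c(OCc3ccccc3)cc(OCc3ccccc3)cc2O[C@@H]1c1ccc(OCc2ccccc2)cc1
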